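**Strategy.** The flavone is disconnected at the aryl ether bond O1–C8a of ring C. Ring A is symmetric about its C4a–C7 axis (6-OMe mirrors 8-OMe). C5 and C8a, the two positions ortho to the C4 ketone, can therefore both start as C–Br and need not be told apart. The precursor is a 2-methoxy-1,3-diketone bearing a 4-benzyloxy-2,6-dibromo-3,5-dimethoxyphenyl group on one carbonyl and a 4-benzyloxyphenyl group on the other. Copper-catalysed O-arylation of its enolate forms O1–C8a, closes the pyranone and fixes the full flavone skeleton in one operation. The surviving C5 bromide becomes the peri oxygen, and all benzyl groups fall together at the end.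

Key step: step 5

Remark: the target has no stereocentre. The central carbon of the diketone precursor is a configurationally labile centre (keto–enol exchange), so that compound is drawn without configuration and carried as the racemic keto/enol mixture. Flavone numbering (O1 to C8a, rings A, B, C) is used from the ring closure onward.

Step 1
Reactants: 1 2,6-dimethoxyphenol
Product: 2 2-(benzyloxy)-1,3-dimethoxybenzene
Conditions: BnBr (1.1 equiv), K2CO3 (1.5 equiv), DMF, 60 °C
Reagents that add atoms: benzyl bromide, BrCc1ccccc1
Why: Williamson ether synthesis: the phenoxide of 1 displaces bromide from the SN2-active benzylic halide, and masking the phenol removes its dominant para-directing effect before the bromination and gives a group that survives strong base and copper catalysis.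

Step 2
Reactants: 2 2-(benzyloxy)-1,3-dimethoxybenzene
Product: 3 3-(benzyloxy)-1,5-dibromo-2,4-dimethoxybenzene
Conditions: NBS (2.15 equiv), MeCN, 0 °C → 40 °C, dark
Reagents that add atoms: N-bromosuccinimide, O=C1CCC(=O)N1Br
Why: Electrophilic aromatic bromination (SEAr) with NBS in a polar solvent: the benzyloxy group, squeezed between two methoxy groups, is twisted out of conjugation, so the methoxy groups steer both bromines to C4 and C6 of 2 (each ortho to one OMe and para to the other) and leave the single C5–H between them, while the absence of free HBr and of light spares the benzyl ether and its CH2.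

Step 3
Reactants: 3 3-(benzyloxy)-1,5-dibromo-2,4-dimethoxybenzene; 4 N,2-dimethoxy-N-methylacetamide
Product: 7 1-[4-(benzyloxy)-2,6-dibromo-3,5-dimethoxyphenyl]-2-methoxyethan-1-one, via aryllithium 5 (not isolated), via tetrahedral lithium adduct 6 (not isolated)
Conditions: LDA (1.15 equiv), THF, −78 °C (3 added to the base), 45 min; 4 (1.3 equiv), −78 → −40 °C; 1 M HCl
Reagents that add atoms: none
Why: Deprotonative lithiation followed by a Weinreb ketone synthesis: the only hydrogen on the ring sits between two inductively acidifying bromines and is removed by LDA at −78 °C, where aryllithium 5 does not yet lose LiBr, and the N,O-chelated adduct 6 keeps the carbonyl masked until the acidic quench so that no second addition occurs.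

Step 4
Reactants: 7 1-[4-(benzyloxy)-2,6-dibromo-3,5-dimethoxyphenyl]-2-methoxyethan-1-one; 8 4-(benzyloxy)benzoyl chloride
Product: 11 1-[4-(benzyloxy)-2,6-dibromo-3,5-dimethoxyphenyl]-3-[4-(benzyloxy)phenyl]-2-methoxypropane-1,3-dione, via lithium enolate 9 (not isolated), via lithium diketonate 10 (not isolated)
Conditions: LiHMDS (2.2 equiv), THF, −78 °C, 45 min; 8 (1.05 equiv), −78 → 0 °C; 1 M HCl
Reagents that add atoms: none
Why: Claisen-type C-acylation of a ketone lithium enolate with an aroyl chloride: the methoxy-chelated Z-enolate 9 reacts at its unhindered carbon terminus because its oxygen is screened by the orthogonal dibromoaryl ring, and the second equivalent of base stores the more acidic product as diketonate 10, which prevents proton exchange and double acylation.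

Step 5
Reactants: 11 1-[4-(benzyloxy)-2,6-dibromo-3,5-dimethoxyphenyl]-3-[4-(benzyloxy)phenyl]-2-methoxypropane-1,3-dione
Product: 13 7,4'-bis(benzyloxy)-5-bromo-3,6,8-trimethoxyflavone, via caesium enolate 12 (not isolated)
Conditions: CuI (10 mol%), 1,10-phenanthroline (20 mol%), Cs2CO3 (2 equiv), 4 Å MS, 1,4-dioxane, 95 °C, Ar
Reagents that add atoms: none
Why: Cs2CO3 turns 11 into the caesium enolate 12, whose ring B-side oxygen binds phenanthroline-ligated monovalent copper; assisted by the adjacent C4 carbonyl, copper adds oxidatively into one ortho C–Br bond to give a seven-membered trivalent-copper metallacycle, and C–O reductive elimination forms O1–C8a and returns the catalyst. The closest known reaction type is the intramolecular Ullmann-type O-arylation of 1-(2-haloaryl)-1,3-diketones to chromones and flavones, applied here without change of bond type or substrate class. Ring C closes as a six-membered ring with the leaving bromide outside it (6-exo with respect to the C–Br bond), and any uncatalysed addition–elimination share would count as 6-endo-trig with respect to the C4a=C8a bond conjugated to C4=O and would lead to the same product. No stereocentre is created, and the labile centre of 11 vanishes as it becomes the sp2 carbon C3. The step needs O- over C-arylation and the correct oxygen, both secured by ring size because the central carbon or the ring A-side oxygen could only build four-membered rings, and it needs no choice between the bromines because rotation about C4–C4a interchanges them and either closure gives the same 13. Product 13 holds no further nucleophile, and the amine-free solvent and the sieves keep the activated peri bromide and the retro-Claisen-prone diketone from being consumed.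

Step 6
Reactants: 13 7,4'-bis(benzyloxy)-5-bromo-3,6,8-trimethoxyflavone
Product: 14 5,7,4'-tris(benzyloxy)-3,6,8-trimethoxyflavone
Conditions: BnOH (3 equiv), CuI (20 mol%), 3,4,7,8-tetramethyl-1,10-phenanthroline (40 mol%), Cs2CO3 (2 equiv), toluene, 110 °C, Ar
Reagents that add atoms: benzyl alcohol, OCc1ccccc1
Why: Ullmann-type copper-catalysed C–O coupling of an aryl bromide with a primary alcohol: the peri C4 carbonyl activates C5–Br electronically and chelates copper (the effect that makes 1-haloanthraquinones and 2-halobenzoyl compounds good Ullmann substrates), and an anhydrous alkoxide in place of hydroxide avoids hydrolytic opening and retro-Claisen cleavage of ring C while delivering a group that leaves in the final hydrogenolysis.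

Step 7
Reactants: 14 5,7,4'-tris(benzyloxy)-3,6,8-trimethoxyflavone
Product: 15 5,7,4'-trihydroxy-3,6,8-trimethoxyflavone (target)
Conditions: H2 (1 atm), 10% Pd/C, THF–MeOH, rt
Reagents that add atoms: none
Why: Catalytic hydrogenolysis of aryl benzyl ethers: all three O–CH2Ph bonds should be cleaved at room temperature under one atmosphere of hydrogen, while the tetrasubstituted vinylogous-ester C2=C3 bond, the C4 carbonyl and the three methyl ethers are inert under these conditions.

**Compound list**
1 | 2,6-dimethoxyphenol | COc1cccc(OC)c1O | starting material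
2 | 2-(benzyloxy)-1,3-dimethoxybenzene | COc1cccc(OC)c1OCc1ccccc1 | intermediate
3 | 3-(benzyloxy)-1,5-dibromo-2,4-dimethoxybenzene | COc1c(Br)cc(Br)c(OC)c1OCc1ccccc1 | intermediate
4 | N,2-dimethoxy-N-methylacetamide | COCC(=O)N(C)OC | starting material
5 | [4-(benzyloxy)-2,6-dibromo-3,5-dimethoxyphenyl]lithium | [Li]c1c(Br)c(OC)c(OCc2ccccc2)c(OC)c1Br | intermediate
6 | lithium 1-[4-(benzyloxy)-2,6-dibromo-3,5-dimethoxyphenyl]-2-methoxy-1-[methoxy(methyl)amino]ethan-1-olate (racemic) | [Li+].COCC([O-])(N(C)OC)c1c(Br)c(OC)c(OCc2ccccc2)c(OC)c1Br | intermediate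
7 | 1-[4-(benzyloxy)-2,6-dibromo-3,5-dimethoxyphenyl]-2-methoxyethan-1-one | COCC(=O)c1c(Br)c(OC)c(OCc2ccccc2)c(OC)c1Br | intermediate
8 | 4-(benzyloxy)benzoyl chloride | O=C(Cl)c1ccc(OCc2ccccc2)cc1 | starting material
9 | lithium (Z)-1-[4-(benzyloxy)-2,6-dibromo-3,5-dimethoxyphenyl]-2-methoxyethen-1-olate | [Li+].CO/C=C(\[O-])c1c(Br)c(OC)c(OCc2ccccc2)c(OC)c1Br | intermediate
10 | lithium enolate of diketone 11 (enolate oxygen on the ring B side, cis to the ring A acyl group) | [Li+].CO/C(C(=O)c1c(Br)c(OC)c(OCc2ccccc2)c(OC)c1Br)=C(/[O-])c1ccc(OCc2ccccc2)cc1 | intermediate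
11 | 1-[4-(benzyloxy)-2,6-dibromo-3,5-dimethoxyphenyl]-3-[4-(benzyloxy)phenyl]-2-methoxypropane-1,3-dione (racemic, labile centre) | COC(C(=O)c1ccc(OCc2ccccc2)cc1)C(=O)c1c(Br)c(OC)c(OCc2ccccc2)c(OC)c1Br | intermediate
12 | caesium enolate of diketone 11 (enolate oxygen on the ring B side, cis to the ring A acyl group) | [Cs+].CO/C(C(=O)c1c(Br)c(OC)c(OCc2ccccc2)c(OC)c1Br)=C(/[O-])c1ccc(OCc2ccccc2)cc1 | intermediate
13 | 7,4'-bis(benzyloxy)-5-bromo-3,6,8-trimethoxyflavone | COc1c(OCc2ccccc2)c(OC)c2oc(-c3ccc(OCc4ccccc4)cc3)c(OC)c(=O)c2c1Br | intermediate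
14 | 5,7,4'-tris(benzyloxy)-3,6,8-trimethoxyflavone | COc1c(OCc2ccccc2)c(OC)c2oc(-c3ccc(OCc4ccccc4)cc3)c(OC)c(=O)c2c1OCc1ccccc1 | intermediate
15 | 5,7,4'-trihydroxy-3,6,8-trimethoxyflavone | COc1c(O)c(OC)c2oc(-c3ccc(O)cc3)c(OC)c(=O)c2c1O | target

Total step count: 7. Longest linear sequence: 7 steps (from 1 to 15).

**Steps most likely to fail**

Step 5 (key step). Copper may insert too slowly into the electron-rich, doubly ortho-flanked C–Br bond. Retro-Claisen cleavage of the diketone or reductive loss of bromine could then overtake ring closure. The fallback sets out from 7 and comes back at 13. It puts the ring oxygen on ring A first and closes ring C at O1–C2 instead. Coupling of 7 with one equivalent of (E)-benzaldehyde oxime as a hydroxide surrogate (Pd2(dba)3, tBuBrettPhos, Cs2CO3, DMF, 80 °C) should give the O-aryl oxime 1-[4-(benzyloxy)-2-{[(E)-benzylideneamino]oxy}-6-bromo-3,5-dimethoxyphenyl]-2-methoxyethan-1-one F1. In the basic medium this loses benzonitrile and delivers the phenol 1-[4-(benzyloxy)-2-bromo-6-hydroxy-3,5-dimethoxyphenyl]-2-methoxyethan-1-one F2. The phenoxide deactivates the second bromide, and symmetry again makes the choice of bromide irrelevant. Deprotonation of F2 with LiHMDS (3.2 equiv, THF, −78 °C) and C-acylation with 8 should give the o-hydroxyaryl diketone 1-[4-(benzyloxy)-2-bromo-6-hydroxy-3,5-dimethoxyphenyl]-3-[4-(benzyloxy)phenyl]-2-methoxypropane-1,3-dione F3, the compound a Baker–Venkataraman rearrangement would give. Catalytic TsOH in warm toluene should cyclodehydrate it to 13.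

Step 3. The doubly ortho-flanked, weakly nucleophilic aryllithium may add to the amide too slowly at −78 °C. Warming invites loss of LiBr (aryne formation) and bromine scrambling by halogen–metal exchange. The fallback sets out from 3 and comes back at 11, bypassing steps 3 and 4. Aryllithium 5 is generated as before but trapped at −78 °C with DMF, a small and fast electrophile, to give 4-(benzyloxy)-2,6-dibromo-3,5-dimethoxybenzaldehyde F4. The ring B ketone 1-[4-(benzyloxy)phenyl]-2-methoxyethan-1-one F5 is made from commercial 4-(benzyloxy)phenylmagnesium bromide and 4 (THF, 0 °C). Aldol addition of the lithium enolate of F5 (LiHMDS, THF, −78 °C) to F4 should give 3-[4-(benzyloxy)-2,6-dibromo-3,5-dimethoxyphenyl]-1-[4-(benzyloxy)phenyl]-3-hydroxy-2-methoxypropan-1-one F6 as a mixture of diastereomers. Dess–Martin oxidation (CH2Cl2, rt) then converts it into 11.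

Step 6. C–O bond formation at C5, wedged between the 6-methoxy group and the peri carbonyl, may be slow with the bulky primary alkoxide. Hydride transfer from benzyloxide to copper may then remove the bromine reductively. The fallback sets out from 13 and comes back at 15. It uses the smallest alkoxide and removes the extra methyl group by chelation control. NaOMe and CuBr in DMF–MeOH at 110 °C, a classical exchange on bromoflavones, should give 7,4'-bis(benzyloxy)-3,5,6,8-tetramethoxyflavone F7. Anhydrous AlCl3 in MeCN should cleave only the 5-methyl ether, whose oxygen forms a six-membered aluminium chelate with C4=O, to give 7,4'-bis(benzyloxy)-5-hydroxy-3,6,8-trimethoxyflavone F8. Partial loss of benzyl at this stage would be harmless. Hydrogenolysis as in step 7 then gives 15.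

**Further compounds**
F1 | step 5 | 1-[4-(benzyloxy)-2-{[(E)-benzylideneamino]oxy}-6-bromo-3,5-dimethoxyphenyl]-2-methoxyethan-1-one | COCC(=O)c1c(O/N=C/c2ccccc2)c(OC)c(OCc2ccccc2)c(OC)c1Br
F2 | step 5 | 1-[4-(benzyloxy)-2-bromo-6-hydroxy-3,5-dimethoxyphenyl]-2-methoxyethan-1-one | COCC(=O)c1c(O)c(OC)c(OCc2ccccc2)c(OC)c1Br
F3 | step 5 | 1-[4-(benzyloxy)-2-bromo-6-hydroxy-3,5-dimethoxyphenyl]-3-[4-(benzyloxy)phenyl]-2-methoxypropane-1,3-dione (racemic, labile centre) | COC(C(=O)c1ccc(OCc2ccccc2)cc1)C(=O)c1c(O)c(OC)c(OCc2ccccc2)c(OC)c1Br
F4 | step 3 | 4-(benzyloxy)-2,6-dibromo-3,5-dimethoxybenzaldehyde | O=Cc1c(Br)c(OC)c(OCc2ccccc2)c(OC)c1Br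
F5 | step 3 | 1-[4-(benzyloxy)phenyl]-2-methoxyethan-1-one | COCC(=O)c1ccc(OCc2ccccc2)cc1
F6 | step 3 | 3-[4-(benzyloxy)-2,6-dibromo-3,5-dimethoxyphenyl]-1-[4-(benzyloxy)phenyl]-3-hydroxy-2-methoxypropan-1-one (racemic mixture of diastereomers) | COC(C(=O)c1ccc(OCc2ccccc2)cc1)C(O)c1c(Br)c(OC)c(OCc2ccccc2)c(OC)c1Br
F7 | step 6 | 7,4'-bis(benzyloxy)-3,5,6,8-tetramethoxyflavone | COc1c(OCc2ccccc2)c(OC)c2oc(-c3ccc(OCc4ccccc4)cc3)c(OC)c(=O)c2c1OC
F8 | step 6 | 7,4'-bis(benzyloxy)-5-hydroxy-3,6,8-trimethoxyflavone | COc1c(OCc2ccccc2)c(OC)c2oc(-c3ccc(OCc4ccccc4)cc3)c(OC)c(=O)c2c1O
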